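The earlier runs and the new flask were generated by integration from invented constants; noise was put on by code.

| flask | starting material | reagent | protic impurity | remark | time |
|---|---|---|---|---|---|
| maple | 1.3 × 10⁻⁴ M | 1 equiv | 0.060 mM | run made earlier |  |
| larch | 3.0 × 10⁻⁴ M | 1 equiv | 0.060 mM | run made earlier |  |
| ash | 2.0 × 10⁻⁴ M | 2 equiv | 0.060 mM | run made earlier |  |
| flask | 2.0 × 10⁻⁴ M | 1.00 equiv | 0.0600 mM |  | 6.0 min |

- maple (time / min: starting material / %, target / %, intermediate A / %): 0.500: 42.3, 1.4, 6.2; 0.833: 42.0, 0.7, 5.9; 1.33: 41.5, 1.4, 5.8; 2.00: 42.1, 1.3, 5.7; 4.00: 41.0, 1.5, 6.6; 6.00: 41.3, 1.8, 6.3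
- larch (time / min: starting material / %, target / %, intermediate A / %): 1.00: 50.8, 6.3, 13.0; 2.00: 50.6, 6.4, 13.0; 3.00: 51.1, 6.2, 12.7; 4.00: 50.4, 5.7, 12.8; 5.00: 50.8, 5.9, 13.4; 6.00: 50.6, 5.8, 12.6
- ash (time / min: starting material / %, target / %, intermediate A / %): 0.500: 36.3, 10.3, 14.3; 0.833: 33.7, 10.7, 13.5; 1.50: 35.7, 10.8, 14.3; 3.00: 34.6, 10.5, 13.7; 6.00: 34.5, 11.2, 14.2

(standard deviation of a reading: 0.5 percentage points)

- the numbers in the tables scatter with a standard deviation of 0.5 percentage points
- steps under discussion: starting material + reagent <-> intermediate A; intermediate A <-> intermediate B; reagent + intermediate B <-> target; starting material + protic impurity -> quenched substrate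
- the reaction counts as stopped when no species that holds the starting material changes by six tenths of a point or more over the second half of the time

- which holds at 6.0 min: what has brought the reaction to rest, or that it has not come to rest (the reagent has run out first / forward and back rates have come level / it is still moving / all of the starting material has reacted)
- part of the starting material gone at 6.0 min
- the target standing at 6.0 min, as a percentage of the starting material charged
- the intermediate A standing at 6.0 min, as a percentage of the starting material charged

Reckon the free reagent R first: at rest, it tells how much of the starting material is held away from the free form S. The runs are flat from their first readings, so we read them as at rest. The flask, with 2.0 × 10⁻⁴ M of starting material, lies above maple and below larch, so we expect rest there too. We assume that the protic impurity takes its whole charge, one for one, so conversion in the flask starts from 30.0%. That leaves 0.140 mM usable. Ash, with 2 equiv of reagent and the same other charges as the flask, reads 65.5% gone at its last reading, and we take that as a loose ceiling.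

Intermediate A and intermediate B each hold one reagent, and the target holds two. So at 1 equivalent, R equals S plus the impurity charge minus the target. The last readings give R = 0.111 mM on maple and 0.194 mM on larch.

Define the hold g, an apparent equilibrium constant, as the starting material in both intermediates and the target, per S and per R. It reads 2.73 mM⁻¹ on maple and 2.99 mM⁻¹ on larch. Then S in the flask is the usable amount divided by 1 + gR, with R from the same balance.

For our high edge on the flask we take larch's hold and no target, which gives 52.2% gone. For the low edge we take maple's hold and larch's target share of the held amount, 19.7%, which gives 50.4%. The scatter of 0.5 percentage points blurs both edges.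

The forecast says forward and back rates have come level, with 50.7% gone, 3.5% target and 9.7% intermediate A, noting that “All three runs are flat from the first point”. Its conversion lies inside our bracket.

In the flask, forward and back rates have come level. It has 51.0% gone, inside our bracket, with 3.56% target and 9.60% intermediate A.

    starting material + reagent ⇌ intermediate A (K = 1300 M⁻¹, k = 740 M⁻¹ s⁻¹)
    intermediate A ⇌ intermediate B (K = 0.820, k = 0.130 s⁻¹)
    reagent + intermediate B ⇌ target (K = 3000 M⁻¹, k = 870 M⁻¹ s⁻¹)
    starting material + protic impurity → quenched substrate (k = 2100 M⁻¹ s⁻¹)

Now carry maple's hold to the neighbour flask with 8.0 × 10⁻⁵ M of starting material, the same equivalents of reagent and the same impurity. Its usable amount is 0.0200 mM. With no target counted, the same balance gives 79.3% gone. That neighbour flask stands at 79.2% gone.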